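## Retrosynthetic overview

1. The target is C2-symmetric (all-E chain; 3S,4S,3'S,4'S = two trans-3,4-diols). It is traced back to (3S,3'S)-7,8,7',8'-tetradehydroastaxanthin **21** by a hydroxyl-directed reduction of both C4 ketones.
2. Both cyclohexenone rings, with their C6–C7 and C5=C6 bonds, are made together in one two-directional operation. The dilithiated C22 heptaene-diyne **6** acylates two molecules of enol lactone **15**; each released ketone enolate closes onto the new ynone (aldol) and the aldol is dehydrated in the same pot.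
3. **6** comes from C10-dialdehyde **3** and two C6 enynyl phosphonium units **2** (double Wittig).
4. **15** comes from Au-catalysed 6-exo-dig lactonisation of the (4S)-4-silyloxy-5-alkynoic acid **14**. The C3 stereocentre is set by Noyori transfer hydrogenation of ynone acid **9**, made from 2,2-dimethylsuccinic anhydride and propynylmagnesium bromide.
5. Ring order: the γ-lactone **11** and δ-enol lactone **15** are only temporary heterocycles; the two carbocycles both form in step 7 and no ring is formed afterwards.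

Assumption: compounds **1**, **3**, **7** and **8** (0.5 M in THF) are taken as catalogue items; the route has not been run and yields are not estimated.

## Route

Step 1
Reactants: 1 (2E)-3-methylpent-2-en-4-yn-1-ol
Product: 2 [(2E)-3-methylpent-2-en-4-yn-1-yl]triphenylphosphonium bromide
Conditions: Ph3P·HBr, MeOH, rt, 24 h; crystallise
Reagents that add atoms: triphenylphosphine hydrobromide [Br-].c1ccc(cc1)[PH+](c1ccccc1)c1ccccc1
Why: Acid-mediated substitution of a primary allylic alcohol by PPh3 (standard allylic phosphonium salt formation of carotenoid chemistry) keeps the 2E geometry and leaves the terminal alkyne untouched.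

Step 2
Reactants: 2 [(2E)-3-methylpent-2-en-4-yn-1-yl]triphenylphosphonium bromide (2.2 eq); 3 (2E,4E,6E)-2,7-dimethylocta-2,4,6-trienedial
Product: 6 (3E,5E,7E,9E,11E,13E,15E)-3,7,12,16-tetramethyloctadeca-3,5,7,9,11,13,15-heptaene-1,17-diyne, via phosphorus ylide 4 (not isolated), via Z-isomer mixture 5 (not isolated)
Conditions: NaOMe (2.3 eq), MeOH/CH2Cl2, 0 °C → rt; then I2 (1 mol%), CH2Cl2, daylight, rt; crystallise
Reagents that add atoms: none
Why: Two-fold Wittig olefination with the semi-stabilised allylic ylide gives E/Z mixtures at the two new double bonds only, and iodine-catalysed equilibration followed by crystallisation gives the thermodynamically preferred all-E heptaene-diyne (methoxide does not deprotonate the terminal alkynes).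

Step 3
Reactants: 7 2,2-dimethylsuccinic anhydride; 8 prop-1-yn-1-ylmagnesium bromide
Product: 9 2,2-dimethyl-4-oxohept-5-ynoic acid
Conditions: 8 (1.05 eq) added slowly to 7, THF, −78 → −20 °C; 1 M HCl
Reagents that add atoms: none
Why: Acylation of an alkynyl Grignard reagent by a cyclic anhydride occurs at the carbonyl remote from the CMe2 group, and the resulting magnesium carboxylate together with inverse addition at low temperature limits a second addition to the ynone.

Step 4
Reactants: 9 2,2-dimethyl-4-oxohept-5-ynoic acid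
Product: 11 (5S)-3,3-dimethyl-5-(prop-1-yn-1-yl)oxolan-2-one, via hydroxy acid 10 (not isolated)
Conditions: RuCl[(S,S)-TsDPEN](p-cymene) (1 mol%), HCO2H/Et3N 5:2, CH2Cl2, 25 °C; 1 M HCl work-up, concentrate
Reagents that add atoms: none
Why: Noyori–Ikariya asymmetric transfer hydrogenation of the ynone, with the alkynyl group in the π-position of the transition state, gives the (S)-propargylic alcohol with the (S,S)-catalyst, and the γ-hydroxy acid lactonises spontaneously (gem-dimethyl effect) without touching the new stereocentre.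

Step 5
Reactants: 11 (5S)-3,3-dimethyl-5-(prop-1-yn-1-yl)oxolan-2-one
Product: 14 (4S)-4-[(tert-butyldimethylsilyl)oxy]-2,2-dimethylhept-5-ynoic acid, via lithium hydroxy carboxylate 12 (not isolated), via bis-silyl compound 13 (not isolated)
Conditions: LiOH·H2O (1.05 eq), THF/H2O, rt, evaporate; TBSCl (2.5 eq), imidazole (5 eq), DMF, rt; AcOH/THF/H2O, rt, 1 h
Reagents that add atoms: lithium hydroxide [Li+].[OH-]; tert-butyldimethylsilyl chloride CC(C)(C)[Si](C)(C)Cl
Why: Saponification, silylation of the carboxylate salt and the alcohol (faster than relactonisation) and selective hydrolysis of the labile silyl ester give the open-chain silyloxy acid with the C–O stereocentre untouched.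

Step 6
Reactants: 14 (4S)-4-[(tert-butyldimethylsilyl)oxy]-2,2-dimethylhept-5-ynoic acid
Product: 15 (5S,6Z)-5-[(tert-butyldimethylsilyl)oxy]-6-ethylidene-3,3-dimethyloxan-2-one
Conditions: AuCl (5 mol%), K2CO3 (10 mol%), MeCN, rt
Reagents that add atoms: none
Why: Gold-catalysed cycloisomerisation of a 5-alkynoic acid proceeds by anti-oxyauration and protodeauration in the 6-exo-dig mode (helped by the gem-dimethyl group), giving the Z-alkylidene δ-enol lactone regiospecifically without affecting the stereocentre.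

Step 7
Reactants: 6 (3E,5E,7E,9E,11E,13E,15E)-3,7,12,16-tetramethyloctadeca-3,5,7,9,11,13,15-heptaene-1,17-diyne; 15 (5S,6Z)-5-[(tert-butyldimethylsilyl)oxy]-6-ethylidene-3,3-dimethyloxan-2-one (2.2 eq)
Product: 20 (3S,3'S)-3,3'-bis[(tert-butyldimethylsilyl)oxy]-7,8,7',8'-tetradehydro-β,β-carotene-4,4'-dione, via dilithium bis-acetylide 16 (not isolated), via ring-opened bis-enolate 17 (not isolated), via bis-aldolate 18 (not isolated), via bis-acetate 19 (not isolated)
Conditions: n-BuLi (2.05 eq), THF, −78 °C; add to 15 (2.2 eq), THF, −78 → −20 °C; Ac2O (4 eq), −20 → 0 °C; DBU (5 eq), 0 °C → rt; Ar, dark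
Reagents that add atoms: none
Why: Proposed new method: each acetylide terminus adds to the activated, non-enolisable (α,α-dimethyl) enol-lactone carbonyl, the tetrahedral adduct expels the ketone enolate regiospecifically at C5, this enolate closes at once onto the adjacent ynone carbonyl (6-enolendo-exo-trig aldol, faster than intermolecular over-addition), and acetylation/E1cB elimination of the tertiary aldolate gives the conjugated C5=C6 bond, so both cyclohexenone rings form in one pot with the C3 silyloxy stereocentre (α' to the ketone, not involved) retained; the closest known reaction type is the Fujimoto–Belleau enol-lactone annulation, here run with an alkynyl nucleophile so that the liberated enolate, not the added carbon, acts as the aldol donor.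

Step 8
Reactants: 20 (3S,3'S)-3,3'-bis[(tert-butyldimethylsilyl)oxy]-7,8,7',8'-tetradehydro-β,β-carotene-4,4'-dione
Product: 21 (3S,3'S)-3,3'-dihydroxy-7,8,7',8'-tetradehydro-β,β-carotene-4,4'-dione
Conditions: HF·pyridine, pyridine, THF, 0 °C → rt, Ar, dark
Reagents that add atoms: none
Why: Fluoride-driven Si–O cleavage under buffered, non-basic conditions frees the two α-ketols without the base-induced enolisation that would epimerise C3 or oxidise the ketol, and the polyene-diyne is inert.

Step 9
Reactants: 21 (3S,3'S)-3,3'-dihydroxy-7,8,7',8'-tetradehydro-β,β-carotene-4,4'-dione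
Product: 22 (3S,4S,3'S,4'S)-7,8,7',8'-tetradehydro-β,β-carotene-3,4,3',4'-tetrol (CNP0283832.1)
Conditions: Me4NBH(OAc)3 (10 eq), MeCN/AcOH 4:1, −30 → −10 °C, Ar, dark; cold aq. NaHCO3/Rochelle salt
Reagents that add atoms: none
Why: In the Saksena–Evans hydroxyl-directed reduction the pseudo-equatorial C3–OH exchanges onto boron and delivers hydride internally to the same face of the C4 carbonyl (axial attack), so the new OH is trans to the C3–OH and C4/C4' are formed as (S), while alkynes and polyene are untouched.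

## Compound list

1 | (2E)-3-methylpent-2-en-4-yn-1-ol | C#C/C(C)=C/CO | starting material
2 | [(2E)-3-methylpent-2-en-4-yn-1-yl]triphenylphosphonium bromide | C#C/C(C)=C/C[P+](c1ccccc1)(c1ccccc1)c1ccccc1.[Br-] | intermediate
3 | (2E,4E,6E)-2,7-dimethylocta-2,4,6-trienedial (C10-dialdehyde) | O=C/C(C)=C/C=C/C=C(\C)C=O | starting material
4 | [(2E)-3-methylpent-2-en-4-yn-1-ylidene]triphenylphosphorane (ylide) | C#C/C(C)=C/C=P(c1ccccc1)(c1ccccc1)c1ccccc1 | intermediate
5 | 5Z/13Z isomers of 6 (crude Wittig mixture; drawn as the 5Z,13Z isomer) | C#C/C(C)=C/C=C\C(C)=C\C=C\C=C(C)\C=C/C=C(\C)C#C | intermediate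
6 | (3E,5E,7E,9E,11E,13E,15E)-3,7,12,16-tetramethyloctadeca-3,5,7,9,11,13,15-heptaene-1,17-diyne | C#C/C(C)=C/C=C/C(C)=C/C=C/C=C(C)/C=C/C=C(\C)C#C | intermediate
7 | 2,2-dimethylsuccinic anhydride (3,3-dimethyloxolane-2,5-dione) | CC1(C)CC(=O)OC1=O | starting material
8 | prop-1-yn-1-ylmagnesium bromide | CC#C[Mg]Br | starting material
9 | 2,2-dimethyl-4-oxohept-5-ynoic acid | CC#CC(=O)CC(C)(C)C(=O)O | intermediate
10 | (4S)-4-hydroxy-2,2-dimethylhept-5-ynoic acid | CC#C[C@@H](O)CC(C)(C)C(=O)O | intermediate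
11 | (5S)-3,3-dimethyl-5-(prop-1-yn-1-yl)oxolan-2-one | CC#C[C@@H]1CC(C)(C)C(=O)O1 | intermediate
12 | lithium (4S)-4-hydroxy-2,2-dimethylhept-5-ynoate | CC#C[C@@H](O)CC(C)(C)C(=O)[O-].[Li+] | intermediate
13 | tert-butyldimethylsilyl (4S)-4-[(tert-butyldimethylsilyl)oxy]-2,2-dimethylhept-5-ynoate | CC#C[C@@H](O[Si](C)(C)C(C)(C)C)CC(C)(C)C(=O)O[Si](C)(C)C(C)(C)C | intermediate
14 | (4S)-4-[(tert-butyldimethylsilyl)oxy]-2,2-dimethylhept-5-ynoic acid | CC#C[C@@H](O[Si](C)(C)C(C)(C)C)CC(C)(C)C(=O)O | intermediate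
15 | (5S,6Z)-5-[(tert-butyldimethylsilyl)oxy]-6-ethylidene-3,3-dimethyloxan-2-one | C/C=C1\OC(=O)C(C)(C)C[C@@H]1O[Si](C)(C)C(C)(C)C | intermediate
16 | 1,18-dilithio derivative of 6 (dilithium bis-acetylide) | [Li]C#C/C(C)=C/C=C/C(C)=C/C=C/C=C(C)/C=C/C=C(\C)C#C[Li] | intermediate
17 | ring-opened bis(ynone) bis(lithium Z-enolate), (4S,29S), all-E chain | C/C=C(\O[Li])[C@@H](O[Si](C)(C)C(C)(C)C)CC(C)(C)C(=O)C#C/C(C)=C/C=C/C(C)=C/C=C/C=C(C)/C=C/C=C(\C)C#CC(=O)C(C)(C)C[C@H](O[Si](C)(C)C(C)(C)C)/C(O[Li])=C/C | intermediate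
18 | dilithium bis-aldolate: (3S,3'S)-3,3'-bis(TBSO)-6,6'-dioxido-5,6,5',6'-tetrahydro-7,8,7',8'-tetradehydro-β,β-carotene-4,4'-dione (C5/C6 epimer mixture) | CC1C(=O)[C@@H](O[Si](C)(C)C(C)(C)C)CC(C)(C)C1(O[Li])C#C/C(C)=C/C=C/C(C)=C/C=C/C=C(C)/C=C/C=C(\C)C#CC1(O[Li])C(C)C(=O)[C@@H](O[Si](C)(C)C(C)(C)C)CC1(C)C | intermediate
19 | bis-acetate of the bis-aldol: (3S,3'S)-6,6'-diacetoxy-3,3'-bis(TBSO)-5,6,5',6'-tetrahydro-7,8,7',8'-tetradehydro-β,β-carotene-4,4'-dione (C5/C6 epimer mixture) | CC1C(=O)[C@@H](O[Si](C)(C)C(C)(C)C)CC(C)(C)C1(OC(C)=O)C#C/C(C)=C/C=C/C(C)=C/C=C/C=C(C)/C=C/C=C(\C)C#CC1(OC(C)=O)C(C)C(=O)[C@@H](O[Si](C)(C)C(C)(C)C)CC1(C)C | intermediate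
20 | (3S,3'S)-3,3'-bis[(tert-butyldimethylsilyl)oxy]-7,8,7',8'-tetradehydro-β,β-carotene-4,4'-dione (all-E) | CC1=C(C#C/C(C)=C/C=C/C(C)=C/C=C/C=C(C)/C=C/C=C(\C)C#CC2=C(C)C(=O)[C@@H](O[Si](C)(C)C(C)(C)C)CC2(C)C)C(C)(C)C[C@H](O[Si](C)(C)C(C)(C)C)C1=O | intermediate
21 | (3S,3'S)-3,3'-dihydroxy-7,8,7',8'-tetradehydro-β,β-carotene-4,4'-dione (7,8,7',8'-tetradehydroastaxanthin, all-E) | CC1=C(C#C/C(C)=C/C=C/C(C)=C/C=C/C=C(C)/C=C/C=C(\C)C#CC2=C(C)C(=O)[C@@H](O)CC2(C)C)C(C)(C)C[C@H](O)C1=O | intermediate
22 | (3S,4S,3'S,4'S)-7,8,7',8'-tetradehydro-β,β-carotene-3,4,3',4'-tetrol (all-E; CNP0283832.1) | CC1=C(C#C/C(C)=C/C=C/C(C)=C/C=C/C=C(C)/C=C/C=C(\C)C#CC2=C(C)[C@H](O)[C@@H](O)CC2(C)C)C(C)(C)C[C@H](O)[C@H]1O | target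

## Step count and risks

Total steps: 9 (steps 1–2 give 6; steps 3–6 give 15; steps 7–9 are the common end).
Longest linear sequence: 7 steps (3 → 4 → 5 → 6 → 7 → 8 → 9).

Most likely to fail:

**Step 7 (two-fold annulation cascade).** Risks are acetylide over-addition to the liberated ynone, incomplete aldol closure or acetylation of the open enolate, and poor solubility of 16. The fallback sets out from 15 and 6 and separates C–C coupling from ring closure. Enol lactone 15 is opened with ethanethiol (cat. Et3N, CH2Cl2) to S-ethyl (4S)-4-[(tert-butyldimethylsilyl)oxy]-2,2-dimethyl-5-oxoheptanethioate F2. Bis-alkyne 6 is then coupled twice with F2 under neutral Pd/Cu thioester–alkyne (Fukuyama-type) conditions (PdCl2(dppf), P(2-furyl)3, CuI, Et3N, DMF), which tolerate the free ketone, to give the isolable acyclic (4S,29S)-4,29-bis[(tert-butyldimethylsilyl)oxy]-6,6,10,14,19,23,27,27-octamethyldotriaconta-10,12,14,16,18,20,22-heptaene-8,24-diyne-3,7,26,30-tetrone F3. Kinetic deprotonation of the two ethyl-ketone CH2 groups (LiHMDS, THF, −78 °C) gives bis-enolate 17, where the fallback comes back to the route; both rings still close in one operation to 20 via 18 and 19.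

**Step 9 (trans-selective reduction).** Risks are insufficient trans selectivity and acid sensitivity of the allylic 4-ol towards the AcOH medium. The fallback sets out from 20 and inverts the order of the last two steps. The silyl ethers are reduced under Luche conditions (NaBH4, CeCl3·7H2O, MeOH/THF, −78 °C); here the C3–OTBS group is locked pseudo-equatorial by the axial C1 methyl, and axial hydride attack gives (3S,4S,3'S,4'S)-3,3'-bis[(tert-butyldimethylsilyl)oxy]-7,8,7',8'-tetradehydro-β,β-carotene-4,4'-diol F4. Neutral desilylation (TBAF, THF, 0 °C) then comes back to the route at 22.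

**Step 3 (anhydride opening).** Risks are regiochemistry and double addition of the Grignard reagent. The fallback sets out from 7. The anhydride is opened at its less hindered carbonyl with N,O-dimethylhydroxylamine (MeNHOMe·HCl, pyridine, CH2Cl2) to 4-[methoxy(methyl)amino]-2,2-dimethyl-4-oxobutanoic acid F1. Its magnesium carboxylate (i-PrMgCl, 1 eq) is treated with 8, whose stable chelated adduct prevents over-addition, and acidic work-up comes back to the route at 9.

## Further compounds

F1 | step 3 | 4-[methoxy(methyl)amino]-2,2-dimethyl-4-oxobutanoic acid | CON(C)C(=O)CC(C)(C)C(=O)O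
F2 | step 7 | S-ethyl (4S)-4-[(tert-butyldimethylsilyl)oxy]-2,2-dimethyl-5-oxoheptanethioate | CCSC(=O)C(C)(C)C[C@H](O[Si](C)(C)C(C)(C)C)C(=O)CC
F3 | step 7 | (4S,29S,all-E)-4,29-bis[(tert-butyldimethylsilyl)oxy]-6,6,10,14,19,23,27,27-octamethyldotriaconta-10,12,14,16,18,20,22-heptaene-8,24-diyne-3,7,26,30-tetrone | CCC(=O)[C@@H](O[Si](C)(C)C(C)(C)C)CC(C)(C)C(=O)C#C/C(C)=C/C=C/C(C)=C/C=C/C=C(C)/C=C/C=C(\C)C#CC(=O)C(C)(C)C[C@H](O[Si](C)(C)C(C)(C)C)C(=O)CC
F4 | step 9 | (3S,4S,3'S,4'S)-3,3'-bis[(tert-butyldimethylsilyl)oxy]-7,8,7',8'-tetradehydro-β,β-carotene-4,4'-diol | CC1=C(C#C/C(C)=C/C=C/C(C)=C/C=C/C=C(C)/C=C/C=C(\C)C#CC2=C(C)[C@H](O)[C@@H](O[Si](C)(C)C(C)(C)C)CC2(C)C)C(C)(C)C[C@H](O[Si](C)(C)C(C)(C)C)[C@H]1O
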